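## Retrosynthetic overview

1. Target ⇒ Wittig mono-methylenation of the C2-symmetric 8,14-diketone-3,21-diol, in which both halves already carry 3β-OH, 5α-H, 9α-H and 10β-Me.
2. Diketone ⇒ exhaustive hydrogenation of a bis(alkylidene) dienedione, which comes from a two-fold ring expansion (1,2-shift of the ring-fusion C–C bond onto a gold-activated diyne) of a bis(1-alkynyl-hydrindenol); this makes both B rings (C9–C10 and C9′–C10′).
3. Diyne ⇒ Glaser–Hay dimerisation (C11–C12) of a 1-ethynyl-hydrindenol, made from (S)-Hajos–Parrish ketone by C1 ethynylation, deconjugative 4,4-dimethylation and 3-ketone reduction.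
4. Hajos–Parrish ketone ⇒ 2-methylcyclopentane-1,3-dione + methyl vinyl ketone (proline aldol sets C10).
5. Ring order: cyclopentane (bought) → ring A (annulation) → ring B by one-carbon expansion of the cyclopentane, on both halves in one operation.

Assumption: the hydroxyls are carried unprotected; iodomethane and the Wittig salt are treated as reagents, while ethynylmagnesium bromide, which supplies C9/C11 of each half, is numbered as a starting material.

## Route

Step 1
Reactants: 1 2-methylcyclopentane-1,3-dione; 2 but-3-en-2-one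
Product: 3 2-methyl-2-(3-oxobutyl)cyclopentane-1,3-dione
Conditions: H2O, AcOH (cat.), 70 °C
Reagents that add atoms: none
Why: Michael addition of the acidic cyclic 1,3-dione to the enone; the product is achiral.

Step 2
Reactants: 3 2-methyl-2-(3-oxobutyl)cyclopentane-1,3-dione
Product: 5 (7aS)-7a-methyl-2,3,7,7a-tetrahydro-1H-indene-1,5(6H)-dione [(S)-Hajos–Parrish ketone], via cis-ketol 4 (not isolated)
Conditions: (S)-proline (3 mol%), DMF, rt; then H2SO4 (cat.), DMF, 95 °C; recrystallise to >99% ee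
Reagents that add atoms: none
Why: Hajos–Parrish–Eder–Sauer–Wiechert reaction, in which the proline enamine aldol desymmetrises the prochiral dione and sets the quaternary centre as 7aS (the future 10β-methyl), followed by acid dehydration of the ketol.

Step 3
Reactants: 5 (S)-Hajos–Parrish ketone; 6 ethynylmagnesium bromide
Product: 7 (1R,7aS)-1-ethynyl-1-hydroxy-7a-methyl-1,2,3,6,7,7a-hexahydro-5H-inden-5-one
Conditions: 6 (1.15 equiv), LaCl3·2LiCl (0.3 equiv), THF, −40 → 0 °C; aq. NH4Cl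
Reagents that add atoms: none
Why: Grignard 1,2-addition to the saturated cyclopentanone, which is more electrophilic than the conjugated carbonyl (same site selectivity as NaBH4), from the α-face anti to the angular methyl, as in steroid 17-ethynylation.

Step 4
Reactants: 7 (1R,7aS)-1-ethynyl-1-hydroxy-7a-methyl-1,2,3,6,7,7a-hexahydro-5H-inden-5-one
Product: 8 (1R,7aS)-1-ethynyl-1-hydroxy-4,4,7a-trimethyl-1,2,4,6,7,7a-hexahydro-5H-inden-5-one
Conditions: KOtBu (3.5 equiv), MeI (6 equiv), t-BuOH–THF, 0 °C → rt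
Reagents that add atoms: iodomethane, CI
Why: deconjugative α,α-dialkylation of the extended dienolate puts both methyls on C4 and moves the alkene to C3=C3a; the hindered tertiary alkoxide and the alkyne C–H are not methylated in t-BuOH (analogy: 4,4-dimethylation of 17-hydroxy-Δ4-3-keto steroids), and no stereocentre is formed.

Step 5
Reactants: 8 (1R,7aS)-1-ethynyl-1-hydroxy-4,4,7a-trimethyl-1,2,4,6,7,7a-hexahydro-5H-inden-5-one
Product: 9 (1R,5S,7aS)-1-ethynyl-4,4,7a-trimethyl-2,4,5,6,7,7a-hexahydro-1H-indene-1,5-diol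
Conditions: NaBH4, MeOH, 0 °C
Reagents that add atoms: none
Why: borohydride reduction with axial hydride delivery from the α-face (opposite the 7a- and axial 4β-methyls) gives the equatorial β-alcohol, the future 3β-OH (S).

Step 6
Reactants: 9 (1R,5S,7aS)-1-ethynyl-4,4,7a-trimethyl-2,4,5,6,7,7a-hexahydro-1H-indene-1,5-diol (2 equiv)
Product: 10 1,1'-(buta-1,3-diyne-1,4-diyl)bis[(1R,5S,7aS)-4,4,7a-trimethyl-2,4,5,6,7,7a-hexahydro-1H-indene-1,5-diol]
Conditions: CuCl (10 mol%), TMEDA (20 mol%), O2 (1 atm), acetone, rt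
Reagents that add atoms: none
Why: Glaser–Hay oxidative homocoupling of the terminal alkyne forms the C11–C12 bond and the C2-symmetric diyne; free hydroxyls are tolerated, and residual minor enantiomer leaves as the separable heterochiral dimer.

Step 7
Reactants: 10 1,1'-(buta-1,3-diyne-1,4-diyl)bis[(1R,5S,7aS)-4,4,7a-trimethyl-2,4,5,6,7,7a-hexahydro-1H-indene-1,5-diol]
Product: 12 (1E,1'E)-1,1'-(ethane-1,2-diylidene)bis[(6S,8aS)-6-hydroxy-5,5,8a-trimethyl-3,5,6,7,8,8a-hexahydronaphthalen-2(1H)-one], via mono-ring-expanded ynenone 11 (not isolated)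
Conditions: [LAu(NCMe)]SbF6 (5 mol%; L = biaryl di(1-adamantyl)phosphine bearing a remote 3′-carboxamide), 2,6-di-tert-butylpyridine (10 mol%), 4 Å MS, 1,2-dichloroethane, 60 °C
Reagents that add atoms: none
Why: Proposed new method: two-fold Au(I)-catalysed alkynyl-carbinol 1,2-shift (semipinacol-type) ring expansion of an unstrained fused cyclopentenol, in which π-activation of each C≡C makes the carbinol-bound alkyne carbon electrophilic, the antiperiplanar bond to the fully substituted allylic ring-fusion carbon (the better migrating group) shifts onto it while the O–H, hydrogen-bonded to the ligand amide, becomes the C8 ketone, and protodeauration gives the (E)-alkylidene ketone; the driving forces are conversion of C≡C into a conjugated enone and relief of cyclopentene strain on going to the octalin, and the closest known reaction type is the Au(I)-catalysed ring expansion of 1-alkynylcyclopropanols and 1-alkynylcyclobutanols to alkylidenecycloalkanones, not shown for five-membered carbinols or for diynes.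

Step 8
Reactants: 12 (1E,1'E)-1,1'-(ethane-1,2-diylidene)bis[(6S,8aS)-6-hydroxy-5,5,8a-trimethyl-3,5,6,7,8,8a-hexahydronaphthalen-2(1H)-one]
Product: 13 1,1'-(ethane-1,2-diyl)bis[(1R,4aR,6S,8aS)-6-hydroxy-5,5,8a-trimethyloctahydronaphthalen-2(1H)-one]
Conditions: H2 (10 atm), 10% Pd/C, EtOAc–EtOH, rt; then K2CO3, MeOH, rt
Reagents that add atoms: none
Why: heterogeneous catalytic hydrogenation adds H2 syn from the α-face opposite the axial 10β- and 4β-methyls, giving both trans-decalins (5α-H) and 9α-H, and the brief base equilibration secures the equatorial 9β side chain next to each ketone.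

Step 9
Reactants: 13 1,1'-(ethane-1,2-diyl)bis[(1R,4aR,6S,8aS)-6-hydroxy-5,5,8a-trimethyloctahydronaphthalen-2(1H)-one]
Product: 14 26-nor-8-oxo-α-onocerin
Conditions: Ph3PCH3Br (1.1 equiv), KOtBu (1.05 equiv), THF–toluene, 0 → 60 °C, stopped near half conversion of C=O; chromatography, recovered 13 recycled
Reagents that add atoms: methyltriphenylphosphonium bromide, C[P+](c1ccccc1)(c1ccccc1)c1ccccc1.[Br-]
Why: Wittig methylenation of one of two equivalent, remote ketones (statistical, about 45% of 14 with 13 recovered and α-onocerin as over-reaction product); the ylide is too weakly basic to consume the hydroxyls, and any C9 epimerisation is biased to the natural equatorial configuration.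

## Compound list

1 | 2-methylcyclopentane-1,3-dione | CC1C(=O)CCC1=O | starting material
2 | but-3-en-2-one (methyl vinyl ketone) | CC(=O)C=C | starting material
3 | 2-methyl-2-(3-oxobutyl)cyclopentane-1,3-dione | CC(=O)CCC1(C)C(=O)CCC1=O | intermediate
4 | (3aS,7aS)-3a-hydroxy-7a-methylhexahydro-1H-indene-1,5(4H)-dione (cis-ketol) | C[C@]12CCC(=O)C[C@@]1(O)CCC2=O | intermediate (not isolated)
5 | (7aS)-7a-methyl-2,3,7,7a-tetrahydro-1H-indene-1,5(6H)-dione [(S)-Hajos–Parrish ketone] | C[C@]12CCC(=O)C=C1CCC2=O | intermediate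
6 | ethynylmagnesium bromide | C#C[Mg]Br | starting material
7 | (1R,7aS)-1-ethynyl-1-hydroxy-7a-methyl-1,2,3,6,7,7a-hexahydro-5H-inden-5-one | C#C[C@]1(O)CCC2=CC(=O)CC[C@]12C | intermediate
8 | (1R,7aS)-1-ethynyl-1-hydroxy-4,4,7a-trimethyl-1,2,4,6,7,7a-hexahydro-5H-inden-5-one | C#C[C@]1(O)CC=C2C(C)(C)C(=O)CC[C@]12C | intermediate
9 | (1R,5S,7aS)-1-ethynyl-4,4,7a-trimethyl-2,4,5,6,7,7a-hexahydro-1H-indene-1,5-diol | C#C[C@]1(O)CC=C2C(C)(C)[C@@H](O)CC[C@]12C | intermediate
10 | 1,1'-(buta-1,3-diyne-1,4-diyl)bis[(1R,5S,7aS)-4,4,7a-trimethyl-2,4,5,6,7,7a-hexahydro-1H-indene-1,5-diol] | C[C@]12CC[C@H](O)C(C)(C)C1=CC[C@@]2(O)C#CC#C[C@]1(O)CC=C2C(C)(C)[C@@H](O)CC[C@]12C | intermediate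
11 | (6S,8aS,E)-1-{3-[(1R,5S,7aS)-1,5-dihydroxy-4,4,7a-trimethyl-2,4,5,6,7,7a-hexahydro-1H-inden-1-yl]prop-2-yn-1-ylidene}-6-hydroxy-5,5,8a-trimethyl-3,5,6,7,8,8a-hexahydronaphthalen-2(1H)-one (mono-ring-expanded ynenone) | O=C1CC=C2C(C)(C)[C@@H](O)CC[C@]2(C)/C1=C\C#C[C@]1(O)CC=C2C(C)(C)[C@@H](O)CC[C@]12C | intermediate (not isolated)
12 | (1E,1'E)-1,1'-(ethane-1,2-diylidene)bis[(6S,8aS)-6-hydroxy-5,5,8a-trimethyl-3,5,6,7,8,8a-hexahydronaphthalen-2(1H)-one] | O=C1CC=C2C(C)(C)[C@@H](O)CC[C@]2(C)/C1=C\C=C1\C(=O)CC=C2C(C)(C)[C@@H](O)CC[C@]12C | intermediate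
13 | 1,1'-(ethane-1,2-diyl)bis[(1R,4aR,6S,8aS)-6-hydroxy-5,5,8a-trimethyloctahydronaphthalen-2(1H)-one] (3β,21α-dihydroxy-26,27-dinor-onocerane-8,14-dione) | O=C1CC[C@H]2C(C)(C)[C@@H](O)CC[C@]2(C)[C@H]1CC[C@H]1C(=O)CC[C@H]2C(C)(C)[C@@H](O)CC[C@]12C | intermediate
14 | 26-nor-8-oxo-α-onocerin | C=C1CC[C@H]2C(C)(C)[C@@H](O)CC[C@]2(C)[C@H]1CC[C@H]1C(=O)CC[C@H]2C(C)(C)[C@@H](O)CC[C@]12C | target

## Step count and risks

Total steps: 9. Longest linear sequence: 9.

**Step 7 (proposed new method).** The 1,2-shift may be too slow on an unstrained ring, the wrong ring bond (C2 side) may migrate, or acid-type dehydration and Meyer–Schuster paths may compete. The fallback uses known chemistry, sets out from 9 and comes back at 13. Lindlar semihydrogenation of 9 gives (1R,5S,7aS)-1-ethenyl-4,4,7a-trimethyl-2,4,5,6,7,7a-hexahydro-1H-indene-1,5-diol F1. Allylic-alcohol-directed epoxidation (VO(acac)2, t-BuOOH) gives (1S,5S,7aS)-4,4,7a-trimethyl-1-(oxiran-2-yl)-2,4,5,6,7,7a-hexahydro-1H-indene-1,5-diol F2, and either oxirane epimer serves. BF3·OEt2 in CH2Cl2 at −78 °C effects the established 2,3-epoxy-alcohol semipinacol ring expansion to (6S,8aR)-6-hydroxy-1-(hydroxymethyl)-5,5,8a-trimethyl-3,5,6,7,8,8a-hexahydronaphthalen-2(1H)-one F3. MsCl/Et3N at the primary hydroxyl gives the primary methanesulfonate of F3 F4, not isolated, which DBU eliminates to (6S,8aS)-6-hydroxy-5,5,8a-trimethyl-1-methylidene-3,5,6,7,8,8a-hexahydronaphthalen-2(1H)-one F5. SmI2/HMPA/t-BuOH in THF at −78 °C then forms C11–C12 by reductive β,β-hydrodimerisation of the enone to give 1,1'-(ethane-1,2-diyl)bis[(1R,6S,8aR)-6-hydroxy-5,5,8a-trimethyl-3,5,6,7,8,8a-hexahydronaphthalen-2(1H)-one] F6. H2, Pd/C and then K2CO3/MeOH convert this into 13.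

**Step 9.** The hindered ketone may need a large excess of ylide, which destroys the stoichiometric control needed for mono-olefination. The fallback sets out from 13 and comes back at 14. Excess Ph3P=CH2 (5 equiv, toluene, 80 °C) converts 13 fully into α-onocerin F7. OsO4 (cat.) with NMO (1.0 equiv) at partial conversion dihydroxylates one exocyclic alkene from the α-face to give 8α,26-dihydroxy-8,26-dihydro-α-onocerin F8, which is easily separated by polarity from recovered α-onocerin. NaIO4 then cleaves it to 14.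

**Step 3.** The Grignard reagent may also attack the enone carbonyl or enolise the substrate. The fallback sets out from 5 and comes back at 9; it also avoids carrying the propargylic alcohol through step 4. Selective ketalisation of the saturated ketone (ethylene glycol, TsOH, 4 Å MS) gives (7a'S)-7a'-methyl-2',3',7',7a'-tetrahydrospiro[[1,3]dioxolane-2,1'-inden]-5'(6'H)-one F9. KOtBu/MeI gives (7a'S)-4',4',7a'-trimethyl-2',4',7',7a'-tetrahydrospiro[[1,3]dioxolane-2,1'-inden]-5'(6'H)-one F10. NaBH4 gives (5'S,7a'S)-4',4',7a'-trimethyl-2',4',5',6',7',7a'-hexahydrospiro[[1,3]dioxolane-2,1'-inden]-5'-ol F11. PPTS in wet acetone releases (5S,7aS)-5-hydroxy-4,4,7a-trimethyl-2,4,5,6,7,7a-hexahydro-1H-inden-1-one F12. Excess 6 with CeCl3 (non-basic, for the easily enolised β,γ-unsaturated ketone) at −78 °C adds from the α-face to give 9.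

## Further compounds

F1 | step 7 | (1R,5S,7aS)-1-ethenyl-4,4,7a-trimethyl-2,4,5,6,7,7a-hexahydro-1H-indene-1,5-diol | C=C[C@]1(O)CC=C2C(C)(C)[C@@H](O)CC[C@]12C
F2 | step 7 | (1S,5S,7aS)-4,4,7a-trimethyl-1-(oxiran-2-yl)-2,4,5,6,7,7a-hexahydro-1H-indene-1,5-diol (both oxirane epimers) | C1OC1[C@]1(O)CC=C2C(C)(C)[C@@H](O)CC[C@]12C
F3 | step 7 | (6S,8aR)-6-hydroxy-1-(hydroxymethyl)-5,5,8a-trimethyl-3,5,6,7,8,8a-hexahydronaphthalen-2(1H)-one (C1 epimers) | OCC1C(=O)CC=C2C(C)(C)[C@@H](O)CC[C@]12C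
F4 | step 7 | [(6S,8aR)-6-hydroxy-5,5,8a-trimethyl-2-oxo-1,2,3,5,6,7,8,8a-octahydronaphthalen-1-yl]methyl methanesulfonate (C1 epimers) | CS(=O)(=O)OCC1C(=O)CC=C2C(C)(C)[C@@H](O)CC[C@]12C
F5 | step 7 | (6S,8aS)-6-hydroxy-5,5,8a-trimethyl-1-methylidene-3,5,6,7,8,8a-hexahydronaphthalen-2(1H)-one | C=C1C(=O)CC=C2C(C)(C)[C@@H](O)CC[C@]12C
F6 | step 7 | 1,1'-(ethane-1,2-diyl)bis[(1R,6S,8aR)-6-hydroxy-5,5,8a-trimethyl-3,5,6,7,8,8a-hexahydronaphthalen-2(1H)-one] | O=C1CC=C2C(C)(C)[C@@H](O)CC[C@]2(C)[C@H]1CC[C@H]1C(=O)CC=C2C(C)(C)[C@@H](O)CC[C@]12C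
F7 | step 9 | α-onocerin | C=C1CC[C@H]2C(C)(C)[C@@H](O)CC[C@]2(C)[C@H]1CC[C@H]1C(=C)CC[C@H]2C(C)(C)[C@@H](O)CC[C@]12C
F8 | step 9 | 8α,26-dihydroxy-8,26-dihydro-α-onocerin | OC[C@@]1(O)CC[C@H]2C(C)(C)[C@@H](O)CC[C@]2(C)[C@H]1CC[C@H]1C(=C)CC[C@H]2C(C)(C)[C@@H](O)CC[C@]12C
F9 | step 3 | (7a'S)-7a'-methyl-2',3',7',7a'-tetrahydrospiro[[1,3]dioxolane-2,1'-inden]-5'(6'H)-one | C[C@]12CCC(=O)C=C1CCC21OCCO1
F10 | step 3 | (7a'S)-4',4',7a'-trimethyl-2',4',7',7a'-tetrahydrospiro[[1,3]dioxolane-2,1'-inden]-5'(6'H)-one | C[C@]12CCC(=O)C(C)(C)C1=CCC21OCCO1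
F11 | step 3 | (5'S,7a'S)-4',4',7a'-trimethyl-2',4',5',6',7',7a'-hexahydrospiro[[1,3]dioxolane-2,1'-inden]-5'-ol | C[C@]12CC[C@H](O)C(C)(C)C1=CCC21OCCO1
F12 | step 3 | (5S,7aS)-5-hydroxy-4,4,7a-trimethyl-2,4,5,6,7,7a-hexahydro-1H-inden-1-one | C[C@]12CC[C@H](O)C(C)(C)C1=CCC2=O
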